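**Retrosynthetic overview**

1. Ring numbering used throughout: C1 (OMe), C2 (H), C3 (2-phenylethyl), C4 (OMe), C5 (OMe), C6 (3-hydroxy-3-methylbutyl). The strategy rests on the C3 phenethyl group lying ortho to the C4 oxygen of the C1/C4 para-dioxygenated benzene ring.
2. Target 12 ⇐ ester 10 (two methyl groups from MeMgBr) ⇐ hydroquinone 9 (O-methylation at C1 and C4).
3. 9 ⇐ para-quinol 8: acid-promoted 1,2-shift of the phenethyl group from C4 to C3 (C3–CH2 bond) with aromatisation.
4. 8 ⇐ methoxyquinone 5 + 2-phenylethylmagnesium bromide (1,2-addition at the C4 carbonyl); 5 ⇐ phenol 4 (para-oxidation) ⇐ aldehyde 1 + ylide 2 (Wittig, hydrogenation).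
5. No ring is formed: the benzene ring of 1 is carried through, dearomatised in steps 3 and 4 and rearomatised in step 5; the phenyl ring is bought.

Key step: step 5

Remark on the chemistry: quinol 8 has one stereocentre (C4). It forms as the racemate and is erased in step 5; the target has no stereocentre.

**Route**

Step 1
Reactants: 1 2-hydroxy-6-methoxybenzaldehyde; 2 methyl (triphenylphosphoranylidene)acetate
Product: 3 methyl (E)-3-(2-hydroxy-6-methoxyphenyl)prop-2-enoate
Conditions: 2 (1.1 equiv), toluene, 60 °C
Reagents that add atoms: none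
Why: Wittig olefination with a stabilised ylide, which tolerates the free phenol and should give the E-alkene, so that closure to 5-methoxycoumarin (which needs the Z-isomer) stays a minor path.

Step 2
Reactants: 3 methyl (E)-3-(2-hydroxy-6-methoxyphenyl)prop-2-enoate
Product: 4 methyl 3-(2-hydroxy-6-methoxyphenyl)propanoate
Conditions: H2 (1 atm), Pd/C, EtOAc, rt
Reagents that add atoms: none
Why: Heterogeneous catalytic hydrogenation reduces only the conjugated alkene; arene, ester and aryl ether are untouched, and the neutral aprotic medium should keep the hydroxy ester from lactonising.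

Step 3
Reactants: 4 methyl 3-(2-hydroxy-6-methoxyphenyl)propanoate
Product: 5 methyl 3-(2-methoxy-3,6-dioxocyclohexa-1,4-dien-1-yl)propanoate
Conditions: (KSO3)2NO (2.5 equiv), KH2PO4, H2O–acetone, 0 °C → rt
Reagents that add atoms: potassium nitrosodisulfonate (KSO3)2NO, [K+].[K+].[O]N(S(=O)(=O)[O-])S(=O)(=O)[O-]
Why: Teuber oxidation: the phenoxyl radical is trapped by a second nitroxide at the free para position (C4), so the para-quinone should form with its new carbonyl next to the methoxy carbon, and the near-neutral buffer spares the ester.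

Step 4
Reactants: 5 methyl 3-(2-methoxy-3,6-dioxocyclohexa-1,4-dien-1-yl)propanoate; 6 (2-bromoethyl)benzene
Product: 8 methyl 3-[3-hydroxy-2-methoxy-6-oxo-3-(2-phenylethyl)cyclohexa-1,4-dien-1-yl]propanoate (racemic), via 2-phenylethylmagnesium bromide 7 (not isolated)
Conditions: 6, Mg, THF, rt; solution of 7 (1.2 equiv) added to 5, THF, −78 °C; aq. NH4Cl
Reagents that add atoms: none
Why: Grignard 1,2-addition to a quinone carbonyl: the C1 carbonyl is deactivated as a vinylogous ester by the C5 methoxy group through C5=C6 and is flanked by the side chain, so attack should go to the C4 carbonyl, where magnesium can also sit between the carbonyl and methoxy oxygens; at −78 °C the methyl ester should be left alone, and the new C4 stereocentre forms as the racemate, which is of no consequence because step 5 removes it.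

Step 5
Reactants: 8 methyl 3-[3-hydroxy-2-methoxy-6-oxo-3-(2-phenylethyl)cyclohexa-1,4-dien-1-yl]propanoate
Product: 9 methyl 3-[3,6-dihydroxy-2-methoxy-4-(2-phenylethyl)phenyl]propanoate
Conditions: CF3CO2H–CH2Cl2 (1:4), 0 °C → rt, N2; evaporate, use crude
Reagents that add atoms: none
Why: Protonation of the C1 carbonyl of the cross-conjugated dienone gives a hydroxypentadienyl cation whose charge is shared by C3 and C5; the phenethyl group then shifts 1,2 from C4 to C3 (forming the C3–CH2 bond), the C4 cation left behind is a protonated ketone, and loss of the C3 proton gives the aromatic hydroquinone. The closest known reaction is the dienone–phenol (quinol) rearrangement of 4-alkyl-4-hydroxycyclohexa-2,5-dienones to alkylhydroquinones in acid, a vinylogous semipinacol shift. No ring is closed and no stereocentre is made; the C4 stereocentre of 8 disappears. The step needs migration to C3 and not to C5: a shift to C5 would give up the methoxy-stabilised cation and build a quaternary methoxy carbon that cannot aromatise and can shift back under the same acid, whereas the shift to the unsubstituted C3 is sealed by irreversible loss of a proton. It also needs the shift to outrun closure of the pendant phenyl ring onto C3 and hydrolysis of the C5 enol ether, which the unactivated, poorly nucleophilic phenyl ring and the anhydrous medium should secure. Keeping the side chain at the ester oxidation level leaves no carbocation precursor next to the phenol that forms at C1, so no chroman can close.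

Step 6
Reactants: 9 methyl 3-[3,6-dihydroxy-2-methoxy-4-(2-phenylethyl)phenyl]propanoate
Product: 10 methyl 3-[2,3,6-trimethoxy-4-(2-phenylethyl)phenyl]propanoate
Conditions: Me2SO4 (3 equiv), K2CO3, degassed acetone, reflux, N2
Reagents that add atoms: dimethyl sulfate, COS(=O)(=O)OC
Why: Williamson O-methylation of both phenoxides; the ester is inert to K2CO3 in dry acetone, and exclusion of air should keep the hydroquinone from reoxidising.

Step 7
Reactants: 10 methyl 3-[2,3,6-trimethoxy-4-(2-phenylethyl)phenyl]propanoate
Product: 12 2-methyl-4-[2,3,6-trimethoxy-4-(2-phenylethyl)phenyl]butan-2-ol, via methyl ketone 11 (not isolated)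
Conditions: MeMgBr (3.5 equiv), THF, 0 °C → rt; aq. NH4Cl
Reagents that add atoms: methylmagnesium bromide, C[Mg]Br
Why: Double Grignard addition to an ester: the ketone formed first is more electrophilic than the ester and takes the second methyl group, the aryl ethers are inert, and the neutral work-up avoids dehydration of the tertiary alcohol.

**Compound list**

1 | 2-hydroxy-6-methoxybenzaldehyde | COc1cccc(O)c1C=O | starting material
2 | methyl (triphenylphosphoranylidene)acetate | COC(=O)C=P(c1ccccc1)(c1ccccc1)c1ccccc1 | starting material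
3 | methyl (E)-3-(2-hydroxy-6-methoxyphenyl)prop-2-enoate | COC(=O)/C=C/c1c(O)cccc1OC | intermediate
4 | methyl 3-(2-hydroxy-6-methoxyphenyl)propanoate | COC(=O)CCc1c(O)cccc1OC | intermediate
5 | methyl 3-(2-methoxy-3,6-dioxocyclohexa-1,4-dien-1-yl)propanoate | COC(=O)CCC1=C(OC)C(=O)C=CC1=O | intermediate
6 | (2-bromoethyl)benzene | BrCCc1ccccc1 | starting material
7 | 2-phenylethylmagnesium bromide | Br[Mg]CCc1ccccc1 | intermediate
8 | methyl 3-[3-hydroxy-2-methoxy-6-oxo-3-(2-phenylethyl)cyclohexa-1,4-dien-1-yl]propanoate (racemic) | COC(=O)CCC1=C(OC)C(O)(CCc2ccccc2)C=CC1=O | intermediate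
9 | methyl 3-[3,6-dihydroxy-2-methoxy-4-(2-phenylethyl)phenyl]propanoate | COC(=O)CCc1c(O)cc(CCc2ccccc2)c(O)c1OC | intermediate
10 | methyl 3-[2,3,6-trimethoxy-4-(2-phenylethyl)phenyl]propanoate | COC(=O)CCc1c(OC)cc(CCc2ccccc2)c(OC)c1OC | intermediate
11 | 4-[2,3,6-trimethoxy-4-(2-phenylethyl)phenyl]butan-2-one | CC(=O)CCc1c(OC)cc(CCc2ccccc2)c(OC)c1OC | intermediate
12 | 2-methyl-4-[2,3,6-trimethoxy-4-(2-phenylethyl)phenyl]butan-2-ol | COc1cc(CCc2ccccc2)c(OC)c(OC)c1CCC(C)(C)O | target

**Step count**

Total steps: 7. Longest linear sequence: 7 steps (1 → 12).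

**Steps most likely to fail**

Step 5. The methoxy-stabilised cation may shift slowly, and it may be diverted in three ways: closure of the phenyl ring onto C3, a phenethyl shift to C5 followed by tautomerisation to an ene-dione, or loss of the enol ether. The fallback sets out from 4 and comes back at 10; it places the phenethyl group at C3 by conjugate addition and not by rearrangement.
- Oxidation of 4 with PhI(OAc)2 (2 equiv) in MeOH should give the para-quinone monoketal methyl 3-(2,3,3-trimethoxy-6-oxocyclohexa-1,4-dien-1-yl)propanoate F1.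
- The cuprate (PhCH2CH2)2CuMgBr, made from 7 and CuBr·SMe2 in THF at −78 °C, should add to the unsubstituted enone carbon C3 and give methyl 3-[2,3,3-trimethoxy-6-oxo-4-(2-phenylethyl)cyclohex-1-en-1-yl]propanoate F2.
- p-TsOH in CH2Cl2 should eliminate methanol and aromatise F2 to methyl 3-[6-hydroxy-2,3-dimethoxy-4-(2-phenylethyl)phenyl]propanoate F3.
- Methylation of F3 with Me2SO4 and K2CO3 in acetone gives 10.

Step 4. The Grignard reagent may reduce the quinone by electron transfer, add in conjugate fashion at C2 or C3, displace the C5 methoxy group, or attack the C1 carbonyl. The fallback sets out from 4 and comes back at 8; it replaces the quinone by a monoketal in which C1 is masked and C4 is the only ketone.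
- Methylation of 4 (Me2SO4, K2CO3, acetone) gives the symmetrical methyl 3-(2,6-dimethoxyphenyl)propanoate F4.
- Vilsmeier formylation (POCl3, DMF, then aq. NaOAc) can only give methyl 3-(3-formyl-2,6-dimethoxyphenyl)propanoate F5.
- Baeyer–Villiger oxidation with mCPBA in CH2Cl2 gives the aryl formate methyl 3-[3-(formyloxy)-2,6-dimethoxyphenyl]propanoate F6.
- K2CO3 in MeOH cleaves F6 to methyl 3-(3-hydroxy-2,6-dimethoxyphenyl)propanoate F7.
- PhI(OAc)2 in MeOH should oxidise F7 to the monoketal methyl 3-(2,6,6-trimethoxy-3-oxocyclohexa-1,4-dien-1-yl)propanoate F8.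
- Addition of 7 in THF at −78 °C to the C4 ketone should give methyl 3-[3-hydroxy-2,6,6-trimethoxy-3-(2-phenylethyl)cyclohexa-1,4-dien-1-yl]propanoate F9.
- Dilute aqueous acetic acid in THF at rt should hydrolyse the ketal of F9 to 8.

Step 6. The hydroquinone dianion may reoxidise in air to a quinone, the C4 hydroxyl flanked by two substituents may alkylate slowly, and part of 9 may already have closed onto the ester in step 5. The fallback sets out from 9 and comes back at 12; it uses that ring closure as a protecting group and reverses the order of O-methylation and Grignard addition.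
- Catalytic p-TsOH in refluxing toluene should close 9 fully to the lactone 6-hydroxy-5-methoxy-7-(2-phenylethyl)-3,4-dihydro-2H-1-benzopyran-2-one F10, which is no longer a free hydroquinone.
- MeI and K2CO3 in acetone methylate the remaining C4 phenol to 5,6-dimethoxy-7-(2-phenylethyl)-3,4-dihydro-2H-1-benzopyran-2-one F11.
- MeMgBr in THF opens the lactone to 2-(3-hydroxy-3-methylbutyl)-3,4-dimethoxy-5-(2-phenylethyl)phenol F12.
- Me2SO4 and K2CO3 in acetone methylate the single phenol of F12, not the tertiary alcohol, and give 12.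

**Further compounds**

F1 | step 5 | methyl 3-(2,3,3-trimethoxy-6-oxocyclohexa-1,4-dien-1-yl)propanoate | COC(=O)CCC1=C(OC)C(OC)(OC)C=CC1=O
F2 | step 5 | methyl 3-[2,3,3-trimethoxy-6-oxo-4-(2-phenylethyl)cyclohex-1-en-1-yl]propanoate (racemic) | COC(=O)CCC1=C(OC)C(OC)(OC)C(CCc2ccccc2)CC1=O
F3 | step 5 | methyl 3-[6-hydroxy-2,3-dimethoxy-4-(2-phenylethyl)phenyl]propanoate | COC(=O)CCc1c(O)cc(CCc2ccccc2)c(OC)c1OC
F4 | step 4 | methyl 3-(2,6-dimethoxyphenyl)propanoate | COC(=O)CCc1c(OC)cccc1OC
F5 | step 4 | methyl 3-(3-formyl-2,6-dimethoxyphenyl)propanoate | COC(=O)CCc1c(OC)ccc(C=O)c1OC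
F6 | step 4 | methyl 3-[3-(formyloxy)-2,6-dimethoxyphenyl]propanoate | COC(=O)CCc1c(OC)ccc(OC=O)c1OC
F7 | step 4 | methyl 3-(3-hydroxy-2,6-dimethoxyphenyl)propanoate | COC(=O)CCc1c(OC)ccc(O)c1OC
F8 | step 4 | methyl 3-(2,6,6-trimethoxy-3-oxocyclohexa-1,4-dien-1-yl)propanoate | COC(=O)CCC1=C(OC)C(=O)C=CC1(OC)OC
F9 | step 4 | methyl 3-[3-hydroxy-2,6,6-trimethoxy-3-(2-phenylethyl)cyclohexa-1,4-dien-1-yl]propanoate (racemic) | COC(=O)CCC1=C(OC)C(O)(CCc2ccccc2)C=CC1(OC)OC
F10 | step 6 | 6-hydroxy-5-methoxy-7-(2-phenylethyl)-3,4-dihydro-2H-1-benzopyran-2-one | O=C1CCc2c(O1)cc(CCc3ccccc3)c(O)c2OC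
F11 | step 6 | 5,6-dimethoxy-7-(2-phenylethyl)-3,4-dihydro-2H-1-benzopyran-2-one | O=C1CCc2c(O1)cc(CCc3ccccc3)c(OC)c2OC
F12 | step 6 | 2-(3-hydroxy-3-methylbutyl)-3,4-dimethoxy-5-(2-phenylethyl)phenol | CC(C)(O)CCc1c(O)cc(CCc2ccccc2)c(OC)c1OC
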